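**Retrosynthetic overview**
- The C-8 ester comes from Yamaguchi acylation with a PMB-protected 2-(hydroxymethyl)acrylic acid, followed by removal of both PMB ethers. The C-11 methyl comes from lactone enolate methylation, and the trans γ-lactone (last ring) from the 6R allylic alcohol and the C-7 acetate arm.
- The ten-membered ring (third ring event) comes from Grob fragmentation of a cis-fused bicyclo[5.3.0]decene 1,3-diol monomesylate. Cutting the C-6/C-10 fusion bond gives the C-6 ketone and the Z C-1=C-10 olefin, while the ring-cis C-4=C-5 olefin is carried over from the seven-membered ring.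
- The seven-membered ring (second) comes from ring-closing metathesis after vinyl addition to the cyclopentanone. The C-1/C-10 pair comes from an anti reductive aldol of a 2-methylcyclopentenone with a C-1 to C-4/C-15 aldehyde.
- The five-membered ring (first, purchased) is (R)-4-silyloxycyclopent-2-enone, which supplies C-6 to C-10 and the C-8 oxygen; α-methylation adds C-14 and α′-alkylation with a bromoacetate adds C-11/C-12 and sets C-7.
- Side fragments: the aldehyde from 2-methylidenepropane-1,3-diol (etherification, Claisen) and the acid from 2-(bromomethyl)acrylic acid.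

Assumption: the SMILES is read literally, so both ring double bonds are cis within the ring (C-1=C-10 is Z; C-4=C-5 is E by CIP only because of the CH2OH group) and the configuration is 6R,7R,8S,11S; carbons are labelled C-1 to C-15 in germacrane numbering. The route has not been run; conditions are proposed from precedent.

**Step 1**
Reactants: 1 2-methylidenepropane-1,3-diol
Product: 2 2-{[(4-methoxybenzyl)oxy]methyl}prop-2-en-1-ol
Conditions: NaH (1.0 equiv), 4-methoxybenzyl chloride (1.0 equiv), Bu4NI (cat.), THF/DMF, 0 °C to rt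
Reagents that add atoms: 4-methoxybenzyl chloride, COc1ccc(CCl)cc1
Why: Williamson ether synthesis on a symmetric diol with one equivalent of base and halide gives the mono-PMB ether statistically (diol recycled), leaving one allylic OH for the next step; no stereocentre is involved.

**Step 2**
Reactants: 2 2-{[(4-methoxybenzyl)oxy]methyl}prop-2-en-1-ol; 3 ethyl vinyl ether
Product: 5 4-{[(4-methoxybenzyl)oxy]methyl}pent-4-enal, via allyl vinyl ether 4 (not isolated)
Conditions: Hg(OAc)2 (5 mol%), ethyl vinyl ether (solvent), reflux; evaporate; toluene, 150 °C, sealed tube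
Reagents that add atoms: none
Why: Mercury-catalysed transvinylation gives the allyl vinyl ether, whose thermal Claisen rearrangement (fragment preparation only) delivers the γ,δ-unsaturated aldehyde carrying the 1,1-disubstituted olefin needed later for metathesis.

**Step 3**
Reactants: 6 2-(bromomethyl)prop-2-enoic acid
Product: 7 2-{[(4-methoxybenzyl)oxy]methyl}prop-2-enoic acid
Conditions: 4-methoxybenzyl alcohol (1.1 equiv), NaH (2.2 equiv), THF, 0 °C to rt; then 1 M HCl to pH 3
Reagents that add atoms: 4-methoxybenzyl alcohol, COc1ccc(CO)cc1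
Why: SN2/SN2′ etherification in which the alkoxide displaces the allylic bromide of the carboxylate salt, whose negative charge suppresses Michael addition to the product.

**Step 4**
Reactants: 8 (4R)-4-[(tert-butyldimethylsilyl)oxy]cyclopent-2-en-1-one
Product: 9 (4R)-4-[(tert-butyldimethylsilyl)oxy]-2-iodocyclopent-2-en-1-one
Conditions: I2 (1.5 equiv), pyridine/CH2Cl2 (1:1), 0 °C to rt
Reagents that add atoms: iodine, II
Why: Johnson α-iodination of an enone (pyridine conjugate addition, iodination of the enolate, elimination) is established on this silyloxy enone and does not touch the C-8 stereocentre.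

**Step 5**
Reactants: 9 (4R)-4-[(tert-butyldimethylsilyl)oxy]-2-iodocyclopent-2-en-1-one
Product: 10 (4R)-4-[(tert-butyldimethylsilyl)oxy]-2-methylcyclopent-2-en-1-one
Conditions: Me4Sn (1.5 equiv), Pd(PhCN)2Cl2 (5 mol%), AsPh3 (10 mol%), CuI (10 mol%), NMP, 80 °C
Reagents that add atoms: tetramethylstannane, C[Sn](C)(C)C
Why: Stille cross-coupling of the α-iodo enone installs the C-14 methyl under neutral conditions that preserve the base-sensitive γ-silyloxy enone.

**Step 6**
Reactants: 10 (4R)-4-[(tert-butyldimethylsilyl)oxy]-2-methylcyclopent-2-en-1-one; 11 tert-butyl bromoacetate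
Product: 12 tert-butyl 2-[(1R,5S)-5-[(tert-butyldimethylsilyl)oxy]-3-methyl-2-oxocyclopent-3-en-1-yl]acetate
Conditions: LiN(iPr)2 (1.1 equiv), THF, −78 °C; 11 (1.3 equiv), DMPU, −78 to −40 °C
Reagents that add atoms: none
Why: Kinetic α′-deprotonation gives the cross-conjugated lithium enolate, whose alkylation by the reactive α-bromo ester occurs anti to the neighbouring silyloxy group, setting C-7 trans to the C-8 oxygen as in the target; at −78 °C loss of silanolate is slow because it would lead to a cyclopentadienone.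

**Step 7**
Reactants: 12 tert-butyl 2-[(1R,5S)-5-[(tert-butyldimethylsilyl)oxy]-3-methyl-2-oxocyclopent-3-en-1-yl]acetate; 5 4-{[(4-methoxybenzyl)oxy]methyl}pent-4-enal
Product: 14 tert-butyl 2-[(1R,3S,5S)-5-[(tert-butyldimethylsilyl)oxy]-3-[(1S)-1-hydroxy-4-{[(4-methoxybenzyl)oxy]methyl}pent-4-en-1-yl]-3-methyl-2-oxocyclopentyl]acetate, via pinacolboron enolate 13 (not isolated)
Conditions: Cu(OAc)2 (5 mol%), 1,2-bis(diphenylphosphino)benzene (6 mol%), pinacolborane (1.0 equiv), THF, −20 °C, 2 h; then 5 (1.3 equiv), −78 to −30 °C; aq. NH4Cl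
Reagents that add atoms: none
Why: Proposed new method: a monovalent copper hydride formed from Cu(OAc)2, the bisphosphine and pinacolborane adds hydride to the β-carbon (C-9) of enone 12, σ-bond metathesis of the copper enolate with pinacolborane gives the tetrasubstituted boron enolate 13 regiospecifically and regenerates the hydride, and this ring-locked E(O)-enolate adds to aldehyde 5 through a closed Zimmerman–Traxler chair with the aldehyde chain equatorial and anti to the C-7 arm, forging the C-1–C-10 bond as the anti aldol (quaternary C-10 S, carbinol C-1 S; a C-10 epimer with the same relative C-1/C-10 configuration would converge later) whose relative configuration fixes the Z olefin in step 10; the closest known reaction types are copper hydride catalysed conjugate reduction of enones, reductive aldol cyclisations and the anti-selective aldol addition of cyclic boron enolates, which have not been merged intermolecularly on a 2-alkylcyclopent-2-enone to make an α-quaternary aldol.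

**Step 8**
Reactants: 14 tert-butyl 2-[(1R,3S,5S)-5-[(tert-butyldimethylsilyl)oxy]-3-[(1S)-1-hydroxy-4-{[(4-methoxybenzyl)oxy]methyl}pent-4-en-1-yl]-3-methyl-2-oxocyclopentyl]acetate
Product: 15 tert-butyl 2-[(1R,2R,3S,5S)-5-[(tert-butyldimethylsilyl)oxy]-2-ethenyl-2-hydroxy-3-[(1S)-1-hydroxy-4-{[(4-methoxybenzyl)oxy]methyl}pent-4-en-1-yl]-3-methylcyclopentyl]acetate
Conditions: CH2=CHMgBr (3 equiv), CeCl3 (3 equiv), THF, −78 °C; aq. NH4Cl at −78 °C
Reagents that add atoms: vinylmagnesium bromide, C=C[Mg]Br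
Why: Organocerium 1,2-addition (Imamoto conditions) adds vinyl to the hindered, enolisable ketone at low temperature without retro-aldol or attack on the tert-butyl ester, from the face opposite the C-7 arm and the C-10 methyl; the new C-6 centre is destroyed in step 10, so its epimer would serve equally.

**Step 9**
Reactants: 15 tert-butyl 2-[(1R,2R,3S,5S)-5-[(tert-butyldimethylsilyl)oxy]-2-ethenyl-2-hydroxy-3-[(1S)-1-hydroxy-4-{[(4-methoxybenzyl)oxy]methyl}pent-4-en-1-yl]-3-methylcyclopentyl]acetate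
Product: 16 tert-butyl 2-[(2S,3R,3aR,8S,8aS)-2-[(tert-butyldimethylsilyl)oxy]-3a,8-dihydroxy-5-{[(4-methoxybenzyl)oxy]methyl}-8a-methyl-1,2,3,3a,6,7,8,8a-octahydroazulen-3-yl]acetate
Conditions: second-generation Hoveyda–Grubbs catalyst (H2IMes)Cl2Ru=CH(C6H4-2-OiPr) (5 mol%), toluene (0.005 M), 80 °C
Reagents that add atoms: none
Why: Ring-closing metathesis of the vinyl carbinol with the 1,1-disubstituted olefin closes the seven-membered ring, in which the new trisubstituted C-4=C-5 bond can only be ring-cis, the geometry required in the target.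

**Step 10**
Reactants: 16 tert-butyl 2-[(2S,3R,3aR,8S,8aS)-2-[(tert-butyldimethylsilyl)oxy]-3a,8-dihydroxy-5-{[(4-methoxybenzyl)oxy]methyl}-8a-methyl-1,2,3,3a,6,7,8,8a-octahydroazulen-3-yl]acetate
Product: 18 tert-butyl 2-[(1R,3E,7Z,10S)-10-[(tert-butyldimethylsilyl)oxy]-4-{[(4-methoxybenzyl)oxy]methyl}-8-methyl-2-oxocyclodeca-3,7-dien-1-yl]acetate, via mesylate 17 (not isolated)
Conditions: MsCl (1.2 equiv), Et3N (2 equiv), CH2Cl2, −20 °C; aqueous wash, evaporate; KN(SiMe3)2 (1.05 equiv), THF, −78 to 0 °C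
Reagents that add atoms: none
Why: Grob (Wharton) fragmentation, a heterolytic ring expansion: selective sulfonylation of the secondary alcohol and deprotonation of the tertiary one give a 1,3-diol monosulfonate whose C-6/C-10 fusion bond can lie anti-periplanar to the C-1 mesylate, so the alkoxide collapses to the C-6 ketone while the five- and seven-membered rings merge into the ten-membered ring; the anti (1S,10S) relationship from step 7 is translated stereospecifically into the Z C-1=C-10 olefin (C-2 and C-9 cis), the ring-cis C-4=C-5 bond is untouched, and using one equivalent of base avoids enolisation of the product.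

**Step 11**
Reactants: 18 tert-butyl 2-[(1R,3E,7Z,10S)-10-[(tert-butyldimethylsilyl)oxy]-4-{[(4-methoxybenzyl)oxy]methyl}-8-methyl-2-oxocyclodeca-3,7-dien-1-yl]acetate
Product: 19 tert-butyl 2-[(1S,2R,3E,7Z,10S)-10-[(tert-butyldimethylsilyl)oxy]-2-hydroxy-4-{[(4-methoxybenzyl)oxy]methyl}-8-methylcyclodeca-3,7-dien-1-yl]acetate
Conditions: (R)-2-methyl-CBS-oxazaborolidine (0.3 equiv), catecholborane (1.8 equiv), toluene, −78 °C; then MeOH, pH 7 buffer
Reagents that add atoms: none
Why: Corey–Bakshi–Shibata reduction, in which the (R)-oxazaborolidine treats the alkenyl side of the enone as the large group and delivers hydride 1,2 to give the 6R allylic alcohol by catalyst control without touching the ester or the olefins.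

**Step 12**
Reactants: 19 tert-butyl 2-[(1S,2R,3E,7Z,10S)-10-[(tert-butyldimethylsilyl)oxy]-2-hydroxy-4-{[(4-methoxybenzyl)oxy]methyl}-8-methylcyclodeca-3,7-dien-1-yl]acetate
Product: 21 (3S,3aS,4S,6Z,10E,11aR)-4-[(tert-butyldimethylsilyl)oxy]-10-{[(4-methoxybenzyl)oxy]methyl}-3,6-dimethyl-3a,4,5,8,9,11a-hexahydrocyclodeca[b]furan-2(3H)-one, via desmethyl lactone 20 (not isolated)
Conditions: LiN(SiMe3)2 (1.05 equiv), THF, −78 to 0 °C; then LiN(iPr)2 (1.5 equiv), −78 °C; MeI (5 equiv), −78 to −40 °C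
Reagents that add atoms: iodomethane, CI
Why: The lithium alkoxide lactonises onto the tert-butyl ester (5-exo transesterification giving the trans-fused γ-lactone; the lithium counter-ion and low temperature disfavour 1,3-silyl migration from O-8), and the lactone enolate is then methylated (enolate alkylation) from the face opposite the adjacent C-8 substituent, giving the 11S methyl trans to C-8, which is also the thermodynamically preferred epimer.

**Step 13**
Reactants: 21 (3S,3aS,4S,6Z,10E,11aR)-4-[(tert-butyldimethylsilyl)oxy]-10-{[(4-methoxybenzyl)oxy]methyl}-3,6-dimethyl-3a,4,5,8,9,11a-hexahydrocyclodeca[b]furan-2(3H)-one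
Product: 22 (3S,3aR,4S,6Z,10E,11aR)-4-hydroxy-10-{[(4-methoxybenzyl)oxy]methyl}-3,6-dimethyl-3a,4,5,8,9,11a-hexahydrocyclodeca[b]furan-2(3H)-one
Conditions: HF·pyridine, pyridine, THF, 0 °C to rt
Reagents that add atoms: none
Why: Fluoride-mediated desilylation frees the C-8 hydroxyl while the PMB ether, the lactone and the olefins are inert to buffered HF·pyridine.

**Step 14**
Reactants: 22 (3S,3aR,4S,6Z,10E,11aR)-4-hydroxy-10-{[(4-methoxybenzyl)oxy]methyl}-3,6-dimethyl-3a,4,5,8,9,11a-hexahydrocyclodeca[b]furan-2(3H)-one; 7 2-{[(4-methoxybenzyl)oxy]methyl}prop-2-enoic acid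
Product: 23 (3S,3aR,4S,6Z,10E,11aR)-10-{[(4-methoxybenzyl)oxy]methyl}-3,6-dimethyl-2-oxo-2,3,3a,4,5,8,9,11a-octahydrocyclodeca[b]furan-4-yl 2-{[(4-methoxybenzyl)oxy]methyl}prop-2-enoate
Conditions: 7 (2 equiv), 2,4,6-trichlorobenzoyl chloride (2 equiv), Et3N, toluene, rt; then 22, DMAP, rt
Reagents that add atoms: none
Why: Yamaguchi esterification through the mixed trichlorobenzoyl anhydride acylates the hindered secondary C-8 alcohol with retention of configuration.

**Step 15**
Reactants: 23 (3S,3aR,4S,6Z,10E,11aR)-10-{[(4-methoxybenzyl)oxy]methyl}-3,6-dimethyl-2-oxo-2,3,3a,4,5,8,9,11a-octahydrocyclodeca[b]furan-4-yl 2-{[(4-methoxybenzyl)oxy]methyl}prop-2-enoate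
Product: 24 (3S,3aR,4S,6Z,10E,11aR)-10-(hydroxymethyl)-3,6-dimethyl-2-oxo-2,3,3a,4,5,8,9,11a-octahydrocyclodeca[b]furan-4-yl 2-(hydroxymethyl)prop-2-enoate
Conditions: DDQ (2.6 equiv), CH2Cl2/pH 7 phosphate buffer (10:1), 0 °C
Reagents that add atoms: none
Why: Oxidative PMB ether cleavage with DDQ removes both allylic PMB groups under neutral conditions that leave the acrylate, the lactone and the ring-cis olefins untouched, giving the target.

**Compound list**
1 | 2-methylidenepropane-1,3-diol | C=C(CO)CO | starting material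
2 | 2-{[(4-methoxybenzyl)oxy]methyl}prop-2-en-1-ol | C=C(CO)COCc1ccc(OC)cc1 | intermediate
3 | ethyl vinyl ether | C=COCC | starting material
4 | 1-({2-[(ethenyloxy)methyl]prop-2-en-1-yl}oxymethyl)-4-methoxybenzene (allyl vinyl ether) | C=COCC(=C)COCc1ccc(OC)cc1 | intermediate
5 | 4-{[(4-methoxybenzyl)oxy]methyl}pent-4-enal | O=CCCC(=C)COCc1ccc(OC)cc1 | intermediate
6 | 2-(bromomethyl)prop-2-enoic acid | C=C(CBr)C(=O)O | starting material
7 | 2-{[(4-methoxybenzyl)oxy]methyl}prop-2-enoic acid | C=C(COCc1ccc(OC)cc1)C(=O)O | intermediate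
8 | (4R)-4-[(tert-butyldimethylsilyl)oxy]cyclopent-2-en-1-one | O=C1C=C[C@H](O[Si](C)(C)C(C)(C)C)C1 | starting material
9 | (4R)-4-[(tert-butyldimethylsilyl)oxy]-2-iodocyclopent-2-en-1-one | O=C1C(I)=C[C@H](O[Si](C)(C)C(C)(C)C)C1 | intermediate
10 | (4R)-4-[(tert-butyldimethylsilyl)oxy]-2-methylcyclopent-2-en-1-one | O=C1C(C)=C[C@H](O[Si](C)(C)C(C)(C)C)C1 | intermediate
11 | tert-butyl bromoacetate (bromoacetic acid, carboxyl protected as tert-butyl ester) | BrCC(=O)OC(C)(C)C | starting material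
12 | tert-butyl 2-[(1R,5S)-5-[(tert-butyldimethylsilyl)oxy]-3-methyl-2-oxocyclopent-3-en-1-yl]acetate | O=C1C(C)=C[C@H](O[Si](C)(C)C(C)(C)C)[C@H]1CC(=O)OC(C)(C)C | intermediate
13 | tert-butyl 2-[(1R,5S)-5-[(tert-butyldimethylsilyl)oxy]-3-methyl-2-[(4,4,5,5-tetramethyl-1,3,2-dioxaborolan-2-yl)oxy]cyclopent-2-en-1-yl]acetate (pinacolboron enolate) | CC1=C(OB2OC(C)(C)C(C)(C)O2)[C@H](CC(=O)OC(C)(C)C)[C@@H](O[Si](C)(C)C(C)(C)C)C1 | intermediate
14 | tert-butyl 2-[(1R,3S,5S)-5-[(tert-butyldimethylsilyl)oxy]-3-[(1S)-1-hydroxy-4-{[(4-methoxybenzyl)oxy]methyl}pent-4-en-1-yl]-3-methyl-2-oxocyclopentyl]acetate | O=C1[C@](C)([C@@H](O)CCC(=C)COCc2ccc(OC)cc2)C[C@H](O[Si](C)(C)C(C)(C)C)[C@H]1CC(=O)OC(C)(C)C | intermediate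
15 | tert-butyl 2-[(1R,2R,3S,5S)-5-[(tert-butyldimethylsilyl)oxy]-2-ethenyl-2-hydroxy-3-[(1S)-1-hydroxy-4-{[(4-methoxybenzyl)oxy]methyl}pent-4-en-1-yl]-3-methylcyclopentyl]acetate | C=C[C@]1(O)[C@](C)([C@@H](O)CCC(=C)COCc2ccc(OC)cc2)C[C@H](O[Si](C)(C)C(C)(C)C)[C@H]1CC(=O)OC(C)(C)C | intermediate
16 | tert-butyl 2-[(2S,3R,3aR,8S,8aS)-2-[(tert-butyldimethylsilyl)oxy]-3a,8-dihydroxy-5-{[(4-methoxybenzyl)oxy]methyl}-8a-methyl-1,2,3,3a,6,7,8,8a-octahydroazulen-3-yl]acetate (cis-fused) | O[C@]12C=C(COCc3ccc(OC)cc3)CC[C@H](O)[C@]2(C)C[C@H](O[Si](C)(C)C(C)(C)C)[C@H]1CC(=O)OC(C)(C)C | intermediate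
17 | 8-O-methanesulfonate of 16 (same configuration) | O[C@]12C=C(COCc3ccc(OC)cc3)CC[C@H](OS(C)(=O)=O)[C@]2(C)C[C@H](O[Si](C)(C)C(C)(C)C)[C@H]1CC(=O)OC(C)(C)C | intermediate
18 | tert-butyl 2-[(1R,3E,7Z,10S)-10-[(tert-butyldimethylsilyl)oxy]-4-{[(4-methoxybenzyl)oxy]methyl}-8-methyl-2-oxocyclodeca-3,7-dien-1-yl]acetate (both ring olefins ring-cis) | O=C1/C=C(/COCc2ccc(OC)cc2)CC/C=C(/C)C[C@H](O[Si](C)(C)C(C)(C)C)[C@H]1CC(=O)OC(C)(C)C | intermediate
19 | tert-butyl 2-[(1S,2R,3E,7Z,10S)-10-[(tert-butyldimethylsilyl)oxy]-2-hydroxy-4-{[(4-methoxybenzyl)oxy]methyl}-8-methylcyclodeca-3,7-dien-1-yl]acetate | O[C@@H]1/C=C(/COCc2ccc(OC)cc2)CC/C=C(/C)C[C@H](O[Si](C)(C)C(C)(C)C)[C@H]1CC(=O)OC(C)(C)C | intermediate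
20 | (3aS,4S,6Z,10E,11aR)-4-[(tert-butyldimethylsilyl)oxy]-10-{[(4-methoxybenzyl)oxy]methyl}-6-methyl-3a,4,5,8,9,11a-hexahydrocyclodeca[b]furan-2(3H)-one | CC(C)(C)[Si](C)(C)O[C@H]1C/C(C)=C\CC/C(COCc3ccc(OC)cc3)=C\[C@H]2OC(=O)C[C@H]12 | intermediate
21 | (3S,3aS,4S,6Z,10E,11aR)-4-[(tert-butyldimethylsilyl)oxy]-10-{[(4-methoxybenzyl)oxy]methyl}-3,6-dimethyl-3a,4,5,8,9,11a-hexahydrocyclodeca[b]furan-2(3H)-one | CC(C)(C)[Si](C)(C)O[C@H]1C/C(C)=C\CC/C(COCc3ccc(OC)cc3)=C\[C@H]2OC(=O)[C@@H](C)[C@H]12 | intermediate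
22 | (3S,3aR,4S,6Z,10E,11aR)-4-hydroxy-10-{[(4-methoxybenzyl)oxy]methyl}-3,6-dimethyl-3a,4,5,8,9,11a-hexahydrocyclodeca[b]furan-2(3H)-one | O[C@H]1C/C(C)=C\CC/C(COCc3ccc(OC)cc3)=C\[C@H]2OC(=O)[C@@H](C)[C@H]12 | intermediate
23 | (3S,3aR,4S,6Z,10E,11aR)-10-{[(4-methoxybenzyl)oxy]methyl}-3,6-dimethyl-2-oxo-2,3,3a,4,5,8,9,11a-octahydrocyclodeca[b]furan-4-yl 2-{[(4-methoxybenzyl)oxy]methyl}prop-2-enoate | C=C(COCc4ccc(OC)cc4)C(=O)O[C@H]1C/C(C)=C\CC/C(COCc3ccc(OC)cc3)=C\[C@H]2OC(=O)[C@@H](C)[C@H]12 | intermediate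
24 | (3S,3aR,4S,6Z,10E,11aR)-10-(hydroxymethyl)-3,6-dimethyl-2-oxo-2,3,3a,4,5,8,9,11a-octahydrocyclodeca[b]furan-4-yl 2-(hydroxymethyl)prop-2-enoate (CNP0167163.4) | C=C(CO)C(=O)O[C@H]1C/C(C)=C\CC/C(CO)=C\[C@H]2OC(=O)[C@@H](C)[C@H]12 | target

**Step count and risks**
Total step count: 15. Longest linear sequence: 12 steps (8 to 24, steps 4 to 15).

Steps most likely to fail:

Step 7 (the proposed new reductive aldol). The risks are 1,2-reduction of the enone, reduction of the aldehyde by residual hydride, and low anti selectivity at the quaternary centre. The known-chemistry fallback sets out from 12, which is reduced 1,4 with catalytic [(Ph3P)CuH]6 and PhMe2SiH to the isolated dimethyl(phenyl)silyl enol ether F1. MeLi (THF, 0 °C) then releases the lithium enolate (Stork–House enolate regeneration), ZnCl2 is added and aldehyde 5 is introduced at −78 °C; this closed-transition-state zinc aldol comes back to the route at 14.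

Step 10 (Grob fragmentation). The risks are that the mesylate cannot reach the anti-periplanar arrangement, that an oxetane forms, or that a wrong C-1 epimer gives the E olefin. The fallback is a different ring expansion and sets out from 16. Dess–Martin oxidation of the secondary alcohol gives the β-hydroxy ketone F2. KN(SiMe3)2 followed by PhNTf2 (THF, −78 °C) effects a retro-aldol ring expansion and traps the regiodefined C-1/C-10 enolate as the ten-membered enol triflate F3, whose geometry would have to be confirmed by NOE. Pd(OAc)2/PPh3 with HCO2H/Et3N then reduces the triflate to C–H, and the fallback comes back to the route at 18.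

Step 11 (CBS reduction). The risk is that the catalyst does not override the conformational bias of the ten-membered enone, so the 6S alcohol dominates. The fallback sets out from 18: Luche reduction (NaBH4, CeCl3·7H2O, MeOH, −78 °C) is taken to the substrate-controlled 6S allylic alcohol F4. Mitsunobu reaction with 4-nitrobenzoic acid (PPh3, DIAD) inverts C-6 to give the 6R 4-nitrobenzoate F5, and methanolysis (K2CO3, MeOH) comes back to the route at 19.

**Further compounds**
F1 | step 7 | tert-butyl 2-[(1R,5S)-5-[(tert-butyldimethylsilyl)oxy]-2-{[dimethyl(phenyl)silyl]oxy}-3-methylcyclopent-2-en-1-yl]acetate | CC1=C(O[Si](C)(C)c2ccccc2)[C@H](CC(=O)OC(C)(C)C)[C@@H](O[Si](C)(C)C(C)(C)C)C1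
F2 | step 10 | tert-butyl 2-[(2S,3R,3aR,8aR)-2-[(tert-butyldimethylsilyl)oxy]-3a-hydroxy-5-{[(4-methoxybenzyl)oxy]methyl}-8a-methyl-8-oxo-1,2,3,3a,6,7,8,8a-octahydroazulen-3-yl]acetate | O[C@]12C=C(COCc3ccc(OC)cc3)CCC(=O)[C@]2(C)C[C@H](O[Si](C)(C)C(C)(C)C)[C@H]1CC(=O)OC(C)(C)C
F3 | step 10 | tert-butyl 2-[(1R,3E,7E,10S)-10-[(tert-butyldimethylsilyl)oxy]-4-{[(4-methoxybenzyl)oxy]methyl}-8-methyl-2-oxo-7-{[(trifluoromethyl)sulfonyl]oxy}cyclodeca-3,7-dien-1-yl]acetate (both ring olefins ring-cis) | O=C1/C=C(/COCc2ccc(OC)cc2)CC/C(OS(=O)(=O)C(F)(F)F)=C(/C)C[C@H](O[Si](C)(C)C(C)(C)C)[C@H]1CC(=O)OC(C)(C)C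
F4 | step 11 | tert-butyl 2-[(1S,2S,3E,7Z,10S)-10-[(tert-butyldimethylsilyl)oxy]-2-hydroxy-4-{[(4-methoxybenzyl)oxy]methyl}-8-methylcyclodeca-3,7-dien-1-yl]acetate | O[C@H]1/C=C(/COCc2ccc(OC)cc2)CC/C=C(/C)C[C@H](O[Si](C)(C)C(C)(C)C)[C@H]1CC(=O)OC(C)(C)C
F5 | step 11 | (1R,2E,6Z,9S,10S)-10-(2-tert-butoxy-2-oxoethyl)-9-[(tert-butyldimethylsilyl)oxy]-3-{[(4-methoxybenzyl)oxy]methyl}-7-methylcyclodeca-2,6-dien-1-yl 4-nitrobenzoate | O=C(O[C@@H]1/C=C(/COCc2ccc(OC)cc2)CC/C=C(/C)C[C@H](O[Si](C)(C)C(C)(C)C)[C@H]1CC(=O)OC(C)(C)C)c3ccc(cc3)[N+](=O)[O-]
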